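**Retrosynthetic overview**

1. The target is an ester between two C13-epimeric 8,13-epoxy-2,3-secolabdane diacids. The last disconnection is the ester between the C3 acid of the vinyl half and the primary C15–OH of the 13R,14R-diol half, and both halves are drawn from one common intermediate.
2. That intermediate has a C8 tertiary alcohol and a (13Z)-allylic alcohol side chain. Sharpless epoxidation with D-(−)- or L-(+)-tartrate, then 6-exo opening of the epoxide at C13 by the C8–OH, closes the pyran (O, C8, C9, C11, C12, C13; formed last) and sets C13/C14 for either half. The vinyl group of the left half comes from its 14,15-diol.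
3. Ring B (C5–C10) is not made as a six-membered ring. A cyclopentanone holding C5, C6, C7, C8 (C=O) and C10 is joined at C8 to a nerol-derived C9 carbanion and enlarged by a seleno-semipinacol 1,2-shift of C10 from C8 to C9. This inserts C9 between C8 and C10 and leaves a C8 ketone (then C8=CH2, then C8(CH3)OH).
4. Enabling feature: C8 is the only oxygen-bearing carbon of ring B and lies between the quaternary C10 (the best migrating group) and the H-bearing C9. A C8 carbinol can push its C8–C10 ring bond onto an exocyclic C9, and the C9–H next to the new C8 ketone lets C9 equilibrate to the needed equatorial epimer.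
5. The cyclopentanone comes from 2-methylcyclopent-2-enone by enantioselective Mukaiyama–Michael addition (C5) and trans enolate alkylation (C10). Ring order: cyclopentane, then ring B by enlargement, then the pyran.

Key step: step 8

Remark: labdane numbering is used (ring B = C5–C10, pyran oxygen between C8 and C13, acids C2 and C3); the target is read as 5S,8S,9S,10R in both halves, 13S in the vinyl half and 13R,14R in the diol half; TBS = tert-butyldimethylsilyl, TMSE = 2-(trimethylsilyl)ethyl.

**Route**

Step 1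
Reactants: 1 isobutyryl chloride; 2 2-(trimethylsilyl)ethanol
Product: 3 2-(trimethylsilyl)ethyl 2-methylpropanoate
Conditions: Et3N, CH2Cl2, 0 → 20 °C
Reagents that add atoms: none
Why: Acylation of a primary alcohol by an acid chloride (nucleophilic acyl substitution) installs the fluoride-labile ester that later carries C3; no stereocentre is involved.

Step 2
Reactants: 3 2-(trimethylsilyl)ethyl 2-methylpropanoate
Product: 4 silyl ketene acetal 2-methyl-1-[2-(trimethylsilyl)ethoxy]-1-(trimethylsilyloxy)prop-1-ene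
Conditions: LiN(i-Pr)2, THF, −78 °C; Me3SiCl, −78 → 20 °C
Reagents that add atoms: chlorotrimethylsilane, C[Si](C)(C)Cl
Why: Ester deprotonation and O-silylation of the enolate (silyl ketene acetal formation); the enolate carbon bears two methyl groups, so neither geometry nor a stereocentre arises.

Step 3
Reactants: 4 silyl ketene acetal; 5 2-methylcyclopent-2-en-1-one
Product: 6 2-(trimethylsilyl)ethyl 2-methyl-2-[(1S)-2-methyl-3-(trimethylsilyloxy)cyclopent-2-en-1-yl]propanoate
Conditions: oxazaborolidinium salt prepared from α,α-diphenylprolinol, o-tolylboronic acid and HN(SO2CF3)2 (15 mol%; the catalyst enantiomer that gives the drawn C5 configuration), Ph3PO (20 mol%), toluene, −40 °C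
Reagents that add atoms: none
Why: Catalytic enantioselective Mukaiyama–Michael addition: the chiral boron Lewis acid binds the enone carbonyl and screens one face of the β-carbon, so the ketene acetal adds to the open face and sets C5 (S), while the silyl group ends on the enolate oxygen and keeps the enolate regiodefined.

Step 4
Reactants: 6 silyl enol ether; 7 methyl bromoacetate
Product: 9 methyl 2-[(1R,5S)-1-methyl-2-oxo-5-{2-methyl-1-oxo-1-[2-(trimethylsilyl)ethoxy]propan-2-yl}cyclopentyl]acetate, via lithium enolate 8 (not isolated)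
Conditions: MeLi, THF, 0 °C; then 7, DMPU, −78 → −20 °C
Reagents that add atoms: none
Why: Si–O cleavage by MeLi releases the tetrasubstituted lithium enolate regiospecifically, and SN2 alkylation at C10 occurs anti to the bulky C5 substituent, which sets the quaternary C10 (R) with the acetate arm trans to the propanoate arm.

Step 5
Reactants: 10 nerol
Product: 11 (2Z)-1-(tert-butyldimethylsilyloxy)-3,7-dimethylocta-2,6-diene
Conditions: t-BuMe2SiCl, imidazole, DMF, 0 → 20 °C
Reagents that add atoms: tert-butyldimethylsilyl chloride, CC(C)(C)[Si](C)(C)Cl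
Why: Silyl ether formation at the primary allylic alcohol; the Z double bond that later defines C13/C14 is untouched.

Step 6
Reactants: 11 neryl silyl ether
Product: 12 (4Z)-6-(tert-butyldimethylsilyloxy)-4-methylhex-4-enal
Conditions: O3 (0.95 equiv), pyridine, CH2Cl2, −78 °C; Me2S, −78 → 20 °C
Reagents that add atoms: ozone, [O-][O+]=O
Why: Chemoselective ozonolysis: the electron-richer 6,7-double bond reacts before the 2,3-double bond, which is deactivated by the allylic oxygen, and reductive work-up gives the aldehyde whose carbonyl carbon becomes C9.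

Step 7
Reactants: 12 aldehyde
Product: 13 (2Z)-1-(tert-butyldimethylsilyloxy)-3-methyl-6,6-bis(phenylselanyl)hex-2-ene
Conditions: PhSeH (2.2 equiv), ZnCl2 (0.3 equiv), CH2Cl2, 0 → 20 °C
Reagents that add atoms: benzeneselenol, [SeH]c1ccccc1
Why: Lewis-acid-catalysed selenoacetalisation of the aldehyde (selenium analogue of thioacetal formation) turns C9 into a latent carbanion; no stereocentre is formed.

Step 8
Reactants: 9 cyclopentanone; 13 selenoacetal
Product: 17 (5S,9S,10R)-15-(tert-butyldimethylsilyloxy)-8-oxo-17-nor-2,3-secolabd-13Z-ene-2,3-dioic acid 2-methyl 3-[2-(trimethylsilyl)ethyl] diester, via lithium carbanion 14 (not isolated), via hydroxy selenide 15 (not isolated), via C9-epimeric ketone 16 (not isolated)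
Conditions: 13, n-BuLi, THF, −78 °C; add 9, −78 °C; AcOH (1.0 equiv); AgBF4 (2.5 equiv), CH2Cl2 co-solvent, −40 → 20 °C; then DBU (0.3 equiv), 20 °C
Reagents that add atoms: none
Why: Se/Li exchange on 13 gives the α-selanyl carbanion 14, which adds to the C8 carbonyl of 9 (the C3 ester is neopentyl-shielded and the C2 ester is slower at −78 °C) to give carbinol 15 as a mixture at C8 and C9; after in-flask protonation, monovalent silver binds selenium, and the C8–O lone pair drives a 1,2-shift of the ring bond C8–C10 onto C9 (seleno-semipinacol rearrangement, the selenium counterpart of the Tiffeneau–Demjanov ring enlargement; closest precedent: silver-promoted enlargement of 1-(1-selanylalkyl)cycloalkanols to 2-alkylcycloalkanones). No ring is closed by cyclisation: the five-membered ring C5–C6–C7–C8–C10 grows by one atom into six-membered ring B (C5–C6–C7–C8–C9–C10) because C9 is inserted between C8 and C10, and the same event creates the C8 ketone. C10 migrates with retention and keeps the configuration set in step 4, whereas C9 is formed with inversion from each C9 epimer of 15 and is then funnelled by DBU through the C8 enolate to the one epimer with the equatorial side chain, so all diastereomers of 15 should converge on 17. The selectivity needed is migration of C10 rather than C7, and it is secured by C10 being fully substituted and thus the better migrating group towards the electron-poor C9, while either ring bond can stand anti to C–Se by rotation about C8–C9. Closure of 15 to an oxirane is held back by using the neutral alcohol and a silver salt instead of an alkoxide and base, and the acid released is buffered by the lithium acetate formed in the quench.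

Step 9
Reactants: 17 ring-B ketone
Product: 18 (5S,9R,10S)-15-(tert-butyldimethylsilyloxy)-2,3-secolabda-8(17),13Z-diene-2,3-dioic acid 2-methyl 3-[2-(trimethylsilyl)ethyl] diester (same spatial arrangement as 17)
Conditions: Ph3PCH3Br (2.0 equiv), KOtBu (1.9 equiv), toluene/THF, 0 → 60 °C
Reagents that add atoms: methyltriphenylphosphonium bromide, C[P+](c1ccccc1)(c1ccccc1)c1ccccc1.[Br-]
Why: Wittig methylenation of the C8 ketone supplies C17; C9 is already the thermodynamic epimer, so the basic ylide cannot erode it.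

Step 10
Reactants: 18 exocyclic alkene
Product: 20 (5S,8S,9S,10R)-15-(tert-butyldimethylsilyloxy)-8-hydroxy-2,3-secolabd-13Z-ene-2,3-dioic acid 2-methyl 3-[2-(trimethylsilyl)ethyl] diester, via alkylmercury acetate 19 (not isolated)
Conditions: Hg(OAc)2 (1.05 equiv), THF/H2O 1:1, 0 °C; then 3 M NaOH, NaBH4, 0 °C
Reagents that add atoms: water, O
Why: Oxymercuration–demercuration (Markovnikov hydration) of the 1,1-disubstituted double bond, which reacts faster than the trisubstituted allylic-ether double bond; water enters equatorially, anti to the axial C10 methyl, which sets C8 with equatorial OH and axial C17.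

Step 11
Reactants: 20 silyl ether
Product: 21 (5S,8S,9S,10R)-8,15-dihydroxy-2,3-secolabd-13Z-ene-2,3-dioic acid 2-methyl 3-[2-(trimethylsilyl)ethyl] diester
Conditions: camphorsulfonic acid (0.1 equiv), MeOH/CH2Cl2, 0 °C
Reagents that add atoms: none
Why: Acid-catalysed methanolysis of the primary silyl ether frees the allylic alcohol needed for directed epoxidation; the tertiary alcohol, both esters and the Z-alkene are inert under these conditions.

Step 12
Reactants: 21 diol
Product: 23 (5S,8S,9S,10R,13R,14R)-8,13-epoxy-14,15-dihydroxy-2,3-secolabdane-2,3-dioic acid 2-methyl 3-[2-(trimethylsilyl)ethyl] diester, via epoxy alcohol 22 (not isolated)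
Conditions: Ti(OiPr)4 (0.1 equiv), D-(−)-diethyl tartrate (0.12 equiv), t-BuOOH, 4 Å molecular sieves, CH2Cl2, −20 °C; then camphorsulfonic acid (0.1 equiv), 0 °C
Reagents that add atoms: tert-butyl hydroperoxide, CC(C)(C)OO
Why: Sharpless asymmetric epoxidation of the Z-allylic alcohol under reagent control (D-(−)-tartrate gives the 14R epoxy alcohol, here 13S,14R), after which the C8 hydroxyl opens the epoxide 6-exo at the tertiary C13 with inversion; this closes the trans-fused pyran and sets C13 (R) and C14 (R).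

Step 13
Reactants: 21 diol
Product: 25 (5S,8S,9S,10R,13S,14S)-8,13-epoxy-14,15-dihydroxy-2,3-secolabdane-2,3-dioic acid 2-methyl 3-[2-(trimethylsilyl)ethyl] diester, via epoxy alcohol 24 (not isolated)
Conditions: Ti(OiPr)4 (0.1 equiv), L-(+)-diethyl tartrate (0.12 equiv), t-BuOOH, 4 Å molecular sieves, CH2Cl2, −20 °C; then camphorsulfonic acid (0.1 equiv), 0 °C
Reagents that add atoms: tert-butyl hydroperoxide, CC(C)(C)OO
Why: The same Sharpless epoxidation with the enantiomeric tartrate gives the 13R,14S epoxide, and the same 6-exo opening at C13 with inversion closes the pyran with C13 (S), the configuration of the vinyl half.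

Step 14
Reactants: 25 left-half diol
Product: 26 (5S,8S,9S,10R,13S)-8,13-epoxy-2,3-secolabd-14-ene-2,3-dioic acid 2-methyl 3-[2-(trimethylsilyl)ethyl] diester
Conditions: PPh3, I2, imidazole, toluene, 110 °C
Reagents that add atoms: none
Why: Garegg–Samuelsson olefination converts the terminal vicinal diol through its iodo-oxyphosphonium intermediate into the vinyl group by reductive elimination; C13 is not touched and the C14 stereocentre disappears.

Step 15
Reactants: 26 left-half diester
Product: 27 (5S,8S,9S,10R,13S)-8,13-epoxy-2,3-secolabd-14-ene-2,3-dioic acid 2-methyl ester (C3 acid free)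
Conditions: n-Bu4NF, THF, 0 → 20 °C; cold dilute HCl to pH 3
Reagents that add atoms: none
Why: Fluoride attack at silicon and β-elimination (fragmentation of the 2-(trimethylsilyl)ethyl ester) frees only the hindered C3 acid, because the cleavage does not depend on access to the carbonyl, and the C2 methyl ester stays.

Step 16
Reactants: 27 left-half C3 acid; 23 right-half diol
Product: 29 C3(left)–O–C15(right) ester of 27 and 23 (left C2 methyl ester; right C2 methyl ester and C3 2-(trimethylsilyl)ethyl ester; C14–OH free), via acid chloride 28 (not isolated)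
Conditions: 27, 1-chloro-N,N,2-trimethylprop-1-en-1-amine, CH2Cl2, 0 → 20 °C; then 23, pyridine, DMAP (0.2 equiv), 0 → 40 °C
Reagents that add atoms: none
Why: Neutral acid chloride formation and DMAP-catalysed acylation (nucleophilic acyl substitution); the neopentyl-type acyl chloride should take the primary C15 hydroxyl and leave the secondary C14 hydroxyl next to quaternary C13.

Step 17
Reactants: 29 protected dimer
Product: 31 CNP0107285.2 (target), via monoacid dimethyl ester 30 (not isolated)
Conditions: n-Bu4NF, THF, 20 °C; then LiOH, THF/H2O, 20 → 35 °C; cold dilute HCl to pH 3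
Reagents that add atoms: lithium hydroxide, [Li+].[OH-]
Why: Fluoride fragmentation of the remaining 2-(trimethylsilyl)ethyl ester followed by saponification of the two unhindered methyl esters; the linking ester is α-quaternary (pivalate-like) and should survive LiOH at this temperature, and no acid strong enough to ionise the tertiary allylic ether is used.

**Compound list**

1 | isobutyryl chloride | CC(C)C(Cl)=O | starting material
2 | 2-(trimethylsilyl)ethanol | C[Si](C)(C)CCO | starting material
3 | 2-(trimethylsilyl)ethyl 2-methylpropanoate | CC(C)C(=O)OCC[Si](C)(C)C | intermediate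
4 | 2-methyl-1-[2-(trimethylsilyl)ethoxy]-1-(trimethylsilyloxy)prop-1-ene (silyl ketene acetal) | CC(C)=C(O[Si](C)(C)C)OCC[Si](C)(C)C | intermediate
5 | 2-methylcyclopent-2-en-1-one | CC1=CCCC1=O | starting material
6 | 2-(trimethylsilyl)ethyl 2-methyl-2-[(1S)-2-methyl-3-(trimethylsilyloxy)cyclopent-2-en-1-yl]propanoate | C[Si](C)(C)OC1=C(C)[C@@H](C(C)(C)C(=O)OCC[Si](C)(C)C)CC1 | intermediate
7 | methyl bromoacetate | COC(=O)CBr | starting material
8 | lithium (3S)-2-methyl-3-{2-methyl-1-oxo-1-[2-(trimethylsilyl)ethoxy]propan-2-yl}cyclopent-1-en-1-olate | [Li+].[O-]C1=C(C)[C@@H](C(C)(C)C(=O)OCC[Si](C)(C)C)CC1 | intermediate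
9 | methyl 2-[(1R,5S)-1-methyl-2-oxo-5-{2-methyl-1-oxo-1-[2-(trimethylsilyl)ethoxy]propan-2-yl}cyclopentyl]acetate (ring = C8, C10, C5, C6, C7) | O=C1CC[C@H](C(C)(C)C(=O)OCC[Si](C)(C)C)[C@@]1(C)CC(=O)OC | intermediate
10 | nerol, (2Z)-3,7-dimethylocta-2,6-dien-1-ol | CC(C)=CCC/C(C)=C\CO | starting material
11 | (2Z)-1-(tert-butyldimethylsilyloxy)-3,7-dimethylocta-2,6-diene | CC(C)=CCC/C(C)=C\CO[Si](C)(C)C(C)(C)C | intermediate
12 | (4Z)-6-(tert-butyldimethylsilyloxy)-4-methylhex-4-enal | O=CCC/C(C)=C\CO[Si](C)(C)C(C)(C)C | intermediate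
13 | (2Z)-1-(tert-butyldimethylsilyloxy)-3-methyl-6,6-bis(phenylselanyl)hex-2-ene | CC(C)(C)[Si](C)(C)OC/C=C(C)\CCC([Se]c1ccccc1)[Se]c1ccccc1 | intermediate
14 | [(4Z)-6-(tert-butyldimethylsilyloxy)-4-methyl-1-(phenylselanyl)hex-4-en-1-yl]lithium | [Li]C([Se]c1ccccc1)CC/C(C)=C\CO[Si](C)(C)C(C)(C)C | intermediate
15 | methyl 2-[(1R,5S)-2-hydroxy-2-[(4Z)-6-(tert-butyldimethylsilyloxy)-4-methyl-1-(phenylselanyl)hex-4-en-1-yl]-1-methyl-5-{2-methyl-1-oxo-1-[2-(trimethylsilyl)ethoxy]propan-2-yl}cyclopentyl]acetate, mixture at C8 and C9 | CC(C)(C)[Si](C)(C)OC/C=C(C)\CCC([Se]c1ccccc1)C1(O)CC[C@H](C(C)(C)C(=O)OCC[Si](C)(C)C)[C@@]1(C)CC(=O)OC | intermediate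
16 | (5S,9R,10R)-15-(tert-butyldimethylsilyloxy)-8-oxo-17-nor-2,3-secolabd-13Z-ene-2,3-dioic acid 2-methyl 3-[2-(trimethylsilyl)ethyl] diester (C9 epimer of 17, axial side chain) | CC(C)(C)[Si](C)(C)OC/C=C(C)\CC[C@@H]1[C@](C)(CC(=O)OC)[C@@H](C(C)(C)C(=O)OCC[Si](C)(C)C)CCC1=O | intermediate
17 | (5S,9S,10R)-15-(tert-butyldimethylsilyloxy)-8-oxo-17-nor-2,3-secolabd-13Z-ene-2,3-dioic acid 2-methyl 3-[2-(trimethylsilyl)ethyl] diester (cyclohexanone ring B; equatorial C9 side chain, axial C10 methyl, equatorial C10 and C5 ester arms) | CC(C)(C)[Si](C)(C)OC/C=C(C)\CC[C@H]1[C@](C)(CC(=O)OC)[C@@H](C(C)(C)C(=O)OCC[Si](C)(C)C)CCC1=O | intermediate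
18 | (5S,9R,10S)-15-(tert-butyldimethylsilyloxy)-2,3-secolabda-8(17),13Z-diene-2,3-dioic acid 2-methyl 3-[2-(trimethylsilyl)ethyl] diester (same spatial arrangement as 17) | CC(C)(C)[Si](C)(C)OC/C=C(C)\CC[C@H]1[C@](C)(CC(=O)OC)[C@@H](C(C)(C)C(=O)OCC[Si](C)(C)C)CCC1=C | intermediate
19 | (5S,8S,9S,10R)-17-(acetoxymercurio)-15-(tert-butyldimethylsilyloxy)-8-hydroxy-2,3-secolabd-13Z-ene-2,3-dioic acid 2-methyl 3-[2-(trimethylsilyl)ethyl] diester | CC(C)(C)[Si](C)(C)OC/C=C(C)\CC[C@H]1[C@](C)(CC(=O)OC)[C@@H](C(C)(C)C(=O)OCC[Si](C)(C)C)CC[C@]1(C[Hg]OC(C)=O)O | intermediate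
20 | (5S,8S,9S,10R)-15-(tert-butyldimethylsilyloxy)-8-hydroxy-2,3-secolabd-13Z-ene-2,3-dioic acid 2-methyl 3-[2-(trimethylsilyl)ethyl] diester (equatorial 8-OH, axial C17) | CC(C)(C)[Si](C)(C)OC/C=C(C)\CC[C@H]1[C@](C)(CC(=O)OC)[C@@H](C(C)(C)C(=O)OCC[Si](C)(C)C)CC[C@]1(C)O | intermediate
21 | (5S,8S,9S,10R)-8,15-dihydroxy-2,3-secolabd-13Z-ene-2,3-dioic acid 2-methyl 3-[2-(trimethylsilyl)ethyl] diester | OC/C=C(C)\CC[C@H]1[C@](C)(CC(=O)OC)[C@@H](C(C)(C)C(=O)OCC[Si](C)(C)C)CC[C@]1(C)O | intermediate
22 | (5S,8S,9S,10R,13S,14R)-13,14-epoxy-8,15-dihydroxy-2,3-secolabdane-2,3-dioic acid 2-methyl 3-[2-(trimethylsilyl)ethyl] diester | OC[C@H]1O[C@@]1(C)CC[C@H]2[C@](C)(CC(=O)OC)[C@@H](C(C)(C)C(=O)OCC[Si](C)(C)C)CC[C@]2(C)O | intermediate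
23 | (5S,8S,9S,10R,13R,14R)-8,13-epoxy-14,15-dihydroxy-2,3-secolabdane-2,3-dioic acid 2-methyl 3-[2-(trimethylsilyl)ethyl] diester (right half) | OC[C@@H](O)[C@@]1(C)CC[C@H]2[C@](C)(CC(=O)OC)[C@@H](C(C)(C)C(=O)OCC[Si](C)(C)C)CC[C@]2(C)O1 | intermediate
24 | (5S,8S,9S,10R,13R,14S)-13,14-epoxy-8,15-dihydroxy-2,3-secolabdane-2,3-dioic acid 2-methyl 3-[2-(trimethylsilyl)ethyl] diester | OC[C@@H]1O[C@]1(C)CC[C@H]2[C@](C)(CC(=O)OC)[C@@H](C(C)(C)C(=O)OCC[Si](C)(C)C)CC[C@]2(C)O | intermediate
25 | (5S,8S,9S,10R,13S,14S)-8,13-epoxy-14,15-dihydroxy-2,3-secolabdane-2,3-dioic acid 2-methyl 3-[2-(trimethylsilyl)ethyl] diester | OC[C@H](O)[C@]1(C)CC[C@H]2[C@](C)(CC(=O)OC)[C@@H](C(C)(C)C(=O)OCC[Si](C)(C)C)CC[C@]2(C)O1 | intermediate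
26 | (5S,8S,9S,10R,13S)-8,13-epoxy-2,3-secolabd-14-ene-2,3-dioic acid 2-methyl 3-[2-(trimethylsilyl)ethyl] diester | C=C[C@]1(C)CC[C@H]2[C@](C)(CC(=O)OC)[C@@H](C(C)(C)C(=O)OCC[Si](C)(C)C)CC[C@]2(C)O1 | intermediate
27 | (5S,8S,9S,10R,13S)-8,13-epoxy-2,3-secolabd-14-ene-2,3-dioic acid 2-methyl ester (left half, C3 acid free) | C=C[C@]1(C)CC[C@H]2[C@](C)(CC(=O)OC)[C@@H](C(C)(C)C(=O)O)CC[C@]2(C)O1 | intermediate
28 | C3 acid chloride of 27 | C=C[C@]1(C)CC[C@H]2[C@](C)(CC(=O)OC)[C@@H](C(C)(C)C(Cl)=O)CC[C@]2(C)O1 | intermediate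
29 | protected dimer: C3 acyl of 27 on O15 of 23 (two C2 methyl esters, right C3 2-(trimethylsilyl)ethyl ester, free 14-OH) | C=C[C@]1(C)CC[C@H]2[C@](C)(CC(=O)OC)[C@@H](C(C)(C)C(=O)OC[C@@H](O)[C@@]3(C)CC[C@H]4[C@](C)(CC(=O)OC)[C@@H](C(C)(C)C(=O)OCC[Si](C)(C)C)CC[C@]4(C)O3)CC[C@]2(C)O1 | intermediate
30 | dimer with right C3 acid free and both C2 methyl esters | C=C[C@]1(C)CC[C@H]2[C@](C)(CC(=O)OC)[C@@H](C(C)(C)C(=O)OC[C@@H](O)[C@@]3(C)CC[C@H]4[C@](C)(CC(=O)OC)[C@@H](C(C)(C)C(=O)O)CC[C@]4(C)O3)CC[C@]2(C)O1 | intermediate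
31 | CNP0107285.2 | C=C[C@]1(C)CC[C@H]2[C@](C)(CC(=O)O)[C@@H](C(C)(C)C(=O)OC[C@@H](O)[C@@]3(C)CC[C@H]4[C@](C)(CC(=O)O)[C@@H](C(C)(C)C(=O)O)CC[C@]4(C)O3)CC[C@]2(C)O1 | target

**Step count and risks**

Total step count: 17. Longest linear sequence: 13 steps (steps 1, 2, 3, 4, 8, 9, 10, 11, 13, 14, 15, 16, 17).

Steps most likely to fail:

Step 8. The α-selanyl carbanion may enolise the hindered ketone instead of adding to it. The carbinol may close to an oxirane instead of rearranging. The less substituted C7 may migrate in place of C10. The fallback sets out from 12 and 9 and comes back at 17, and it replaces the selenium leaving group by a sulfur-stabilised cation. Aldehyde 12 is converted with PhSH and ZnCl2 into the bis(phenylsulfanyl)acetal F1. Deprotonation (n-BuLi, TMEDA, THF, −78 → 0 °C) gives the lithio derivative F2, which adds to 9 to give the α-hydroxy dithioacetal F3. CuOTf (monovalent copper) and i-Pr2NEt in benzene ionise one C–S bond; the resulting thionium ion at C9 cannot close to an oxirane and should draw the more substituted C10 in the same one-atom ring enlargement, giving the 9-(phenylsulfanyl) ketone F4. Bu3SnH/AIBN removes sulfur through the α-keto radical, and DBU equilibrates C9 (16 to 17).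

Step 3. Turnover may be poor or facial discrimination weak on the α-methyl-substituted enone. The fallback sets out from 4 and 5 and comes back at 9, and it replaces asymmetric catalysis by resolution. The Mukaiyama–Michael addition is run with an achiral Lewis acid (Me3SiOSO2CF3, CH2Cl2, −78 °C) to give 6 together with its enantiomer F5. Step 4 is carried out on the racemate, through enolate 8 and its enantiomer F6, to give 9 together with its enantiomer F7. Preparative chromatography on a chiral stationary phase then delivers 9.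

Step 16. Acyl transfer from the neopentyl-type acid chloride may be slow, allowing competing acylation at O14 or hydrolysis of the chloride. The fallback sets out from 23 and 27 and comes back at 29, and it forms the ester by O-alkylation instead of acylation. Diol 23 is sulfonylated at the primary hydroxyl (TsCl, Et3N, Bu2SnO cat., CH2Cl2) to the 15-tosylate F8. The caesium carboxylate of 27 (Cs2CO3, DMF, 60 °C) then displaces the sulfonate at C15, either directly or through the terminal 14,15-epoxide F9 formed in the basic medium; both paths leave C14 untouched and give 29.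

**Further compounds**

F1 | step 8 | (2Z)-1-(tert-butyldimethylsilyloxy)-3-methyl-6,6-bis(phenylsulfanyl)hex-2-ene | CC(C)(C)[Si](C)(C)OC/C=C(C)\CCC(Sc1ccccc1)Sc1ccccc1
F2 | step 8 | [(4Z)-6-(tert-butyldimethylsilyloxy)-4-methyl-1,1-bis(phenylsulfanyl)hex-4-en-1-yl]lithium | [Li]C(Sc1ccccc1)(Sc1ccccc1)CC/C(C)=C\CO[Si](C)(C)C(C)(C)C
F3 | step 8 | adduct of F2 and 9: C8 carbinol bearing the C9 bis(phenylsulfanyl) carbon (mixture at C8) | CC(C)(C)[Si](C)(C)OC/C=C(C)\CCC(Sc1ccccc1)(Sc1ccccc1)C1(O)CC[C@H](C(C)(C)C(=O)OCC[Si](C)(C)C)[C@@]1(C)CC(=O)OC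
F4 | step 8 | 9-(phenylsulfanyl) derivative of ketone 17 (mixture at C9) | CC(C)(C)[Si](C)(C)OC/C=C(C)\CCC1(Sc2ccccc2)[C@](C)(CC(=O)OC)[C@@H](C(C)(C)C(=O)OCC[Si](C)(C)C)CCC1=O
F5 | step 3 | enantiomer of 6 | C[Si](C)(C)OC1=C(C)[C@H](C(C)(C)C(=O)OCC[Si](C)(C)C)CC1
F6 | step 3 | enantiomer of 8 | [Li+].[O-]C1=C(C)[C@H](C(C)(C)C(=O)OCC[Si](C)(C)C)CC1
F7 | step 3 | enantiomer of 9 | O=C1CC[C@@H](C(C)(C)C(=O)OCC[Si](C)(C)C)[C@]1(C)CC(=O)OC
F8 | step 16 | 15-O-(4-methylbenzenesulfonyl) derivative of 23 | Cc1ccc(cc1)S(=O)(=O)OC[C@@H](O)[C@@]1(C)CC[C@H]2[C@](C)(CC(=O)OC)[C@@H](C(C)(C)C(=O)OCC[Si](C)(C)C)CC[C@]2(C)O1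
F9 | step 16 | (13R,14R)-8,13:14,15-diepoxy-2,3-secolabdane-2,3-dioic acid 2-methyl 3-[2-(trimethylsilyl)ethyl] diester | C1O[C@H]1[C@@]2(C)CC[C@H]3[C@](C)(CC(=O)OC)[C@@H](C(C)(C)C(=O)OCC[Si](C)(C)C)CC[C@]3(C)O2
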